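**Assumption:** 8'' and 9'' are the CH(OH) and C(CH3)2OH carbons of the side chain; the SMILES fixes both the quaternary ring carbon and C-8'' as R.

**Retrosynthetic overview**
- The target comes from a 4-ethylidene-2-(MOM-oxy)pentanedioate: ozonolysis unmasks an α-keto ester, and acid removes all acetals so the tertiary OH lactonises (the butenolide, the only ring made, closes last; both benzene rings are bought).
- That diester comes from an Ireland–Claisen [3,3] rearrangement of an α-(MOM-oxy)-β-aryl propanoate of a chiral allylic alcohol. This step forms the bond to the quaternary carbon and sets it by 1,3-chirality transfer.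
- The allylic alcohol comes from methyl (R)-3-hydroxybutanoate (Fráter–Seebach benzylation, selenoxide elimination).
- The acid comes from 4-bromo-2-iodophenol by two copper-catalysed aryl-Grignard openings of methyl (R)-glycidate; the first one (plus MeMgBr) delivers the 8''R diol.

Abbreviation used in names: Ar = 4-(methoxymethoxy)-3-{[(4R)-2,2,5,5-tetramethyl-1,3-dioxolan-4-yl]methyl}phenyl.

**Step 1**
Reactants: 1 4-bromo-2-iodophenol
Product: 2 4-bromo-2-iodo-1-(methoxymethoxy)benzene
Conditions: MOMCl, iPr2NEt, CH2Cl2, 0 °C → rt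
Reagents that add atoms: chloromethyl methyl ether (MOMCl), COCCl
Why: Williamson-type O-alkylation gives a MOM ether that survives the organomagnesium and enolate steps and is removed in the final acid step; no stereocenter is involved.

**Step 2**
Reactants: 2 4-bromo-2-iodo-1-(methoxymethoxy)benzene; 3 methyl (2R)-oxirane-2-carboxylate
Product: 6 (2R)-1-[5-bromo-2-(methoxymethoxy)phenyl]-3-methylbutane-2,3-diol, via aryl Grignard 4 (not isolated), via hydroxy ester 5 (not isolated)
Conditions: iPrMgCl·LiCl, THF, −40 °C; CuI (10 mol %), 3, −40 → −10 °C; then MeMgBr (4 equiv), 0 °C → rt; aq NH4Cl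
Reagents that add atoms: methylmagnesium bromide, C[Mg]Br
Why: Iodine–magnesium exchange is far faster at C–I than at C–Br, the copper-catalysed SN2 epoxide opening occurs at the CH2 terminus so the purchased R centre of 3 becomes the 8''R carbinol untouched, and double Grignard addition to the ester builds the tertiary alcohol.

**Step 3**
Reactants: 6 (2R)-1-[5-bromo-2-(methoxymethoxy)phenyl]-3-methylbutane-2,3-diol
Product: 7 (4R)-4-{[5-bromo-2-(methoxymethoxy)phenyl]methyl}-2,2,5,5-tetramethyl-1,3-dioxolane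
Conditions: 2,2-dimethoxypropane, PPTS (cat.), CH2Cl2, rt
Reagents that add atoms: 2,2-dimethoxypropane, COC(C)(C)OC
Why: Acid-catalysed transacetalisation (acetonide formation) masks the diol without touching the stereocenter, so Grignard formation and later enolisation are possible.

**Step 4**
Reactants: 7 (4R)-4-{[5-bromo-2-(methoxymethoxy)phenyl]methyl}-2,2,5,5-tetramethyl-1,3-dioxolane; 3 methyl (2R)-oxirane-2-carboxylate
Product: 9 methyl (2R)-2-hydroxy-3-Ar-propanoate, via aryl Grignard 8 (not isolated)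
Conditions: Mg, LiCl, THF, rt; CuI (10 mol %), 3, −40 → 0 °C; aq NH4Cl
Reagents that add atoms: none
Why: Magnesium insertion and copper-catalysed SN2 opening of the glycidate at C3 give the aryl lactate skeleton; its alpha centre (R, from 3) is only a placeholder because enolisation in step 10 erases it.

**Step 5**
Reactants: 9 methyl (2R)-2-hydroxy-3-Ar-propanoate
Product: 10 methyl (2R)-2-(methoxymethoxy)-3-Ar-propanoate
Conditions: MOMCl, iPr2NEt, Bu4NI (cat.), CH2Cl2, 0 °C → rt
Reagents that add atoms: chloromethyl methyl ether (MOMCl), COCCl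
Why: Williamson-type O-alkylation installs a chelating alkoxy group that fixes the enolate geometry in step 10 and is removed in the final acid step.

**Step 6**
Reactants: 10 methyl (2R)-2-(methoxymethoxy)-3-Ar-propanoate
Product: 11 (2R)-2-(methoxymethoxy)-3-Ar-propanoic acid
Conditions: LiOH, THF/MeOH/H2O, 0 °C → rt; then cold 1 M HCl to pH 4
Reagents that add atoms: lithium hydroxide, [Li+].[OH-]
Why: Saponification (BAc2 ester hydrolysis) frees the acid; the acetals are base-stable and any epimerisation at the alpha carbon is irrelevant.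

**Step 7**
Reactants: 12 methyl (3R)-3-hydroxybutanoate; 13 benzyl bromide
Product: 14 methyl (2R,3R)-2-benzyl-3-hydroxybutanoate
Conditions: LiN(iPr)2 (2.2 equiv), THF, −50 → −20 °C; 13, DMPU, −78 → 0 °C
Reagents that add atoms: none
Why: Fráter–Seebach alkylation benzylates the chelated dianion anti to the C3 methyl group; the purchased R carbinol is untouched and the new C2 centre is removed in step 8.

**Step 8**
Reactants: 14 methyl (2R,3R)-2-benzyl-3-hydroxybutanoate
Product: 17 methyl (2E)-2-[(1R)-1-hydroxyethyl]-3-phenylprop-2-enoate, via selenide 15 (not isolated), via selenoxide 16 (not isolated)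
Conditions: LiN(iPr)2 (2.2 equiv), THF, −78 → −20 °C; PhSeBr, −78 °C; then 30% H2O2, pyridine, CH2Cl2, 0 °C → rt
Reagents that add atoms: none
Why: Alpha-selenenylation of the dianion and selenoxide syn-elimination, which proceeds away from the carbinol C–H, give the benzylidene ester (E isomer expected as major, purified) with the R carbinol intact.

**Step 9**
Reactants: 11 (2R)-2-(methoxymethoxy)-3-Ar-propanoic acid; 17 methyl (2E)-2-[(1R)-1-hydroxyethyl]-3-phenylprop-2-enoate
Product: 18 (2R,3E)-3-(methoxycarbonyl)-4-phenylbut-3-en-2-yl (2R)-2-(methoxymethoxy)-3-Ar-propanoate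
Conditions: DCC, DMAP (cat.), CH2Cl2, 0 °C → rt
Reagents that add atoms: none
Why: Steglich esterification acylates the allylic alcohol on oxygen with retention, so the R carbinol that steers the rearrangement is carried into the ester.

**Step 10**
Reactants: 18 (2R,3E)-3-(methoxycarbonyl)-4-phenylbut-3-en-2-yl (2R)-2-(methoxymethoxy)-3-Ar-propanoate
Product: 22 dimethyl (2R,3R,4Z)-4-ethylidene-2-(methoxymethoxy)-2-(Ar-methyl)-3-phenylpentanedioate, via silyl ketene acetal 19 (not isolated), via silyl ester 20 (not isolated), via acid 21 (not isolated)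
Conditions: Me3SiCl/Et3N, LiN(iPr)2, THF, −78 °C (internal quench) → 50 °C; pH 5 buffer; then Me3SiCHN2, PhMe/MeOH, 0 °C
Reagents that add atoms: (trimethylsilyl)diazomethane, C[Si](C)(C)C=[N+]=[N-]
Why: Ireland–Claisen [3,3]-sigmatropic rearrangement of the chelation-controlled Z silyl ketene acetal through a chair with the carbinol methyl equatorial (the cis phenyl penalises the other chair by allylic 1,3-strain) forms the C2–C3 bond and transfers the R carbinol configuration to the quaternary carbon (2R), the carbinol centre becoming the ethylidene group; O-methylation of the acid follows.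

**Step 11**
Reactants: 22 dimethyl (2R,3R,4Z)-4-ethylidene-2-(methoxymethoxy)-2-(Ar-methyl)-3-phenylpentanedioate
Product: 24 methyl (2R)-2-{[3-((2R)-2,3-dihydroxy-3-methylbutyl)-4-hydroxyphenyl]methyl}-4-hydroxy-5-oxo-3-phenyl-2,5-dihydrofuran-2-carboxylate, via keto ester 23 (not isolated)
Conditions: O3, CH2Cl2/MeOH, −78 °C; Me2S, → rt; then HCl (1.25 M in MeOH), 40 °C
Reagents that add atoms: ozone, [O-][O+]=O
Why: Ozonolysis cleaves the electron-poor ethylidene group to the alpha-keto ester, and acidic methanolysis removes both MOM ethers and the acetonide so that the tertiary alcohol lactonises onto the keto ester and the product enolises to the 3-hydroxybutenolide; the quaternary and 8'' centres are untouched and C3 becomes sp2.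

**Compound list**

1 | 4-bromo-2-iodophenol | Oc1ccc(Br)cc1I | starting material
2 | 4-bromo-2-iodo-1-(methoxymethoxy)benzene | COCOc1ccc(Br)cc1I | intermediate
3 | methyl (2R)-oxirane-2-carboxylate (methyl (R)-glycidate) | COC(=O)[C@H]1CO1 | starting material
4 | [5-bromo-2-(methoxymethoxy)phenyl]magnesium chloride | COCOc1ccc(Br)cc1[Mg]Cl | intermediate (not isolated)
5 | methyl (2R)-3-[5-bromo-2-(methoxymethoxy)phenyl]-2-hydroxypropanoate (as its magnesium alkoxide) | COC(=O)[C@H](O)Cc1cc(Br)ccc1OCOC | intermediate (not isolated)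
6 | (2R)-1-[5-bromo-2-(methoxymethoxy)phenyl]-3-methylbutane-2,3-diol | CC(C)(O)[C@H](O)Cc1cc(Br)ccc1OCOC | intermediate
7 | (4R)-4-{[5-bromo-2-(methoxymethoxy)phenyl]methyl}-2,2,5,5-tetramethyl-1,3-dioxolane | CC1(C)O[C@H](Cc2cc(Br)ccc2OCOC)C(C)(C)O1 | intermediate
8 | Ar-magnesium bromide | CC1(C)O[C@H](Cc2cc([Mg]Br)ccc2OCOC)C(C)(C)O1 | intermediate (not isolated)
9 | methyl (2R)-2-hydroxy-3-Ar-propanoate | COC(=O)[C@H](O)Cc1ccc(OCOC)c(C[C@H]2OC(C)(C)OC2(C)C)c1 | intermediate
10 | methyl (2R)-2-(methoxymethoxy)-3-Ar-propanoate | COC(=O)[C@H](OCOC)Cc1ccc(OCOC)c(C[C@H]2OC(C)(C)OC2(C)C)c1 | intermediate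
11 | (2R)-2-(methoxymethoxy)-3-Ar-propanoic acid | OC(=O)[C@H](OCOC)Cc1ccc(OCOC)c(C[C@H]2OC(C)(C)OC2(C)C)c1 | intermediate
12 | methyl (3R)-3-hydroxybutanoate | C[C@@H](O)CC(=O)OC | starting material
13 | benzyl bromide | BrCc1ccccc1 | starting material
14 | methyl (2R,3R)-2-benzyl-3-hydroxybutanoate | C[C@@H](O)[C@@H](Cc1ccccc1)C(=O)OC | intermediate
15 | methyl (3R)-2-benzyl-3-hydroxy-2-(phenylselanyl)butanoate (C2 epimers) | C[C@@H](O)C(Cc1ccccc1)([Se]c1ccccc1)C(=O)OC | intermediate (not isolated)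
16 | methyl (3R)-2-benzyl-3-hydroxy-2-(benzeneseleninyl)butanoate | C[C@@H](O)C(Cc1ccccc1)([Se](=O)c1ccccc1)C(=O)OC | intermediate (not isolated)
17 | methyl (2E)-2-[(1R)-1-hydroxyethyl]-3-phenylprop-2-enoate | C[C@@H](O)/C(C(=O)OC)=C\c1ccccc1 | intermediate
18 | (2R,3E)-3-(methoxycarbonyl)-4-phenylbut-3-en-2-yl (2R)-2-(methoxymethoxy)-3-Ar-propanoate | COCO[C@H](Cc1ccc(OCOC)c(C[C@H]2OC(C)(C)OC2(C)C)c1)C(=O)O[C@H](C)/C(C(=O)OC)=C\c1ccccc1 | intermediate
19 | methyl (2E)-2-[(1R)-1-{[(1Z)-3-Ar-2-(methoxymethoxy)-1-(trimethylsilyloxy)prop-1-en-1-yl]oxy}ethyl]-3-phenylprop-2-enoate | COCO/C(Cc1ccc(OCOC)c(C[C@H]2OC(C)(C)OC2(C)C)c1)=C(\O[Si](C)(C)C)O[C@H](C)/C(C(=O)OC)=C\c1ccccc1 | intermediate (not isolated)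
20 | 5-methyl 1-(trimethylsilyl) (2R,3R,4Z)-4-ethylidene-2-(methoxymethoxy)-2-(Ar-methyl)-3-phenylpentanedioate | C[Si](C)(C)OC(=O)[C@](Cc1ccc(OCOC)c(C[C@H]2OC(C)(C)OC2(C)C)c1)(OCOC)[C@H](c1ccccc1)/C(C(=O)OC)=C/C | intermediate (not isolated)
21 | (2R,3R,4Z)-4-(methoxycarbonyl)-2-(methoxymethoxy)-2-(Ar-methyl)-3-phenylhex-4-enoic acid | OC(=O)[C@](Cc1ccc(OCOC)c(C[C@H]2OC(C)(C)OC2(C)C)c1)(OCOC)[C@H](c1ccccc1)/C(C(=O)OC)=C/C | intermediate (not isolated)
22 | dimethyl (2R,3R,4Z)-4-ethylidene-2-(methoxymethoxy)-2-(Ar-methyl)-3-phenylpentanedioate | COC(=O)[C@](Cc1ccc(OCOC)c(C[C@H]2OC(C)(C)OC2(C)C)c1)(OCOC)[C@H](c1ccccc1)/C(C(=O)OC)=C/C | intermediate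
23 | dimethyl (2R,3S)-2-(methoxymethoxy)-2-(Ar-methyl)-4-oxo-3-phenylpentanedioate | COC(=O)[C@](Cc1ccc(OCOC)c(C[C@H]2OC(C)(C)OC2(C)C)c1)(OCOC)[C@H](c1ccccc1)C(=O)C(=O)OC | intermediate (not isolated)
24 | 8''R,9''-diol versicolactone B | COC(=O)[C@]1(Cc2ccc(O)c(C[C@@H](O)C(C)(C)O)c2)OC(=O)C(O)=C1c1ccccc1 | target

**Totals**
Total step count: 11. Longest linear sequence: 9 steps (1–6, 9, 10, 11).

**Three steps most likely to fail**

Step 10 (Ireland–Claisen). The allyl part is a Michael acceptor and carries a second ester, so Dieckmann or Michael side reactions are possible, and any leak in enolate geometry or chair preference lowers the selectivity at the quaternary carbon. The fallback replaces the rearrangement by alkylation of a dioxolanone enolate (self-regeneration of the stereocenter). It sets out from bromide 7 and comes back at target 24.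
- Grignard 8 from 7 is opened with CuI catalysis onto commercial methyl (2S)-oxirane-2-carboxylate to give methyl (2S)-2-hydroxy-3-Ar-propanoate F1.
- LiOH gives (2S)-2-hydroxy-3-Ar-propanoic acid F2.
- Bis-silylation (Me3SiCl, Et3N) and Me3SiOTf-catalysed condensation with pivalaldehyde at −30 °C give the cis acetal (2S,5S)-2-tert-butyl-5-(Ar-methyl)-1,3-dioxolan-4-one F3.
- Commercial methyl (2Z)-2-(bromomethyl)-3-phenylprop-2-enoate and DABCO give 1-[(2E)-2-(methoxycarbonyl)-3-phenylprop-2-en-1-yl]-1,4-diazabicyclo[2.2.2]octan-1-ium bromide F4.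
- The lithium enolate of F3 (LiN(iPr)2, THF, −78 °C) attacks F4 in SN2′ fashion anti to the tert-butyl group, giving (2S,5R)-2-tert-butyl-5-(Ar-methyl)-5-[2-(methoxycarbonyl)-1-phenylprop-2-en-1-yl]-1,3-dioxolan-4-one F5. The electrophile takes the place of H, which makes the quaternary carbon R.
- NaOMe in MeOH opens the dioxolanone to the methyl ester, and the freed tertiary alkoxide closes onto the acrylate ester to give methyl (2R)-2-(Ar-methyl)-4-methylidene-5-oxo-3-phenyloxolane-2-carboxylate F6.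
- Ozonolysis (O3, then Me2S) gives methyl (2R)-2-(Ar-methyl)-4-hydroxy-5-oxo-3-phenyl-2,5-dihydrofuran-2-carboxylate F7, and HCl in MeOH removes the MOM and acetonide groups to give 24.

Step 8 (selenenylation and selenoxide elimination). Selenenylation of the hindered dianion may be sluggish and the E/Z ratio of the kinetic elimination is uncertain. The fallback builds the benzylidene by aldol addition and E1cB elimination; it sets out from 12 and comes back at 17.
- The dianion of 12 (LiN(iPr)2, 2.2 equiv) adds to benzaldehyde to give methyl (3R)-3-hydroxy-2-[hydroxy(phenyl)methyl]butanoate F8.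
- 1,1'-Carbonyldiimidazole closes the 1,3-diol to methyl (6R)-6-methyl-2-oxo-4-phenyl-1,3-dioxane-5-carboxylate F9.
- DBU triggers E1cB ring opening at the benzylic C–O bond (the conjugated cinnamate is the favoured product), and the resulting carbonate monoester loses CO2 to give 17 with the carbinol untouched.

Step 2 (exchange, glycidate opening and Grignard addition in one flask). The aryl Grignard may attack the glycidate ester, or halide may open the epoxide, before the copper-catalysed opening is complete. The fallback installs the two methyl groups first; it sets out from 3 (and Grignard 4) and comes back at 6.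
- 3 is treated with MeMgBr (2 equiv, THF, −78 °C), where ester addition outruns epoxide opening, to give 2-[(2R)-oxiran-2-yl]propan-2-ol F10.
- F10, as its magnesium alkoxide, is opened at the CH2 terminus by Grignard 4 with CuI catalysis, giving diol 6 directly.

**Further compounds**

F1 | step 10 | methyl (2S)-2-hydroxy-3-Ar-propanoate | COC(=O)[C@@H](O)Cc1ccc(OCOC)c(C[C@H]2OC(C)(C)OC2(C)C)c1
F2 | step 10 | (2S)-2-hydroxy-3-Ar-propanoic acid | OC(=O)[C@@H](O)Cc1ccc(OCOC)c(C[C@H]2OC(C)(C)OC2(C)C)c1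
F3 | step 10 | (2S,5S)-2-tert-butyl-5-(Ar-methyl)-1,3-dioxolan-4-one | CC(C)(C)[C@H]1O[C@@H](Cc2ccc(OCOC)c(C[C@H]3OC(C)(C)OC3(C)C)c2)C(=O)O1
F4 | step 10 | 1-[(2E)-2-(methoxycarbonyl)-3-phenylprop-2-en-1-yl]-1,4-diazabicyclo[2.2.2]octan-1-ium bromide | COC(=O)/C(C[N+]12CCN(CC1)CC2)=C/c1ccccc1.[Br-]
F5 | step 10 | (2S,5R)-2-tert-butyl-5-(Ar-methyl)-5-[2-(methoxycarbonyl)-1-phenylprop-2-en-1-yl]-1,3-dioxolan-4-one | CC(C)(C)[C@H]1O[C@](Cc2ccc(OCOC)c(C[C@H]3OC(C)(C)OC3(C)C)c2)(C(c2ccccc2)C(=C)C(=O)OC)C(=O)O1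
F6 | step 10 | methyl (2R)-2-(Ar-methyl)-4-methylidene-5-oxo-3-phenyloxolane-2-carboxylate | COC(=O)[C@]1(Cc2ccc(OCOC)c(C[C@H]3OC(C)(C)OC3(C)C)c2)OC(=O)C(=C)C1c1ccccc1
F7 | step 10 | methyl (2R)-2-(Ar-methyl)-4-hydroxy-5-oxo-3-phenyl-2,5-dihydrofuran-2-carboxylate | COC(=O)[C@]1(Cc2ccc(OCOC)c(C[C@H]3OC(C)(C)OC3(C)C)c2)OC(=O)C(O)=C1c1ccccc1
F8 | step 8 | methyl (3R)-3-hydroxy-2-[hydroxy(phenyl)methyl]butanoate | C[C@@H](O)C(C(O)c1ccccc1)C(=O)OC
F9 | step 8 | methyl (6R)-6-methyl-2-oxo-4-phenyl-1,3-dioxane-5-carboxylate | C[C@H]1OC(=O)OC(c2ccccc2)C1C(=O)OC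
F10 | step 2 | 2-[(2R)-oxiran-2-yl]propan-2-ol | CC(C)(O)[C@H]1CO1
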